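| setting | eta | theta | flask |
|---|---|---|---|
| J | 20 mM | 20 mM | 20 mM |
| Q | 10 mM | 15 mM | 20.0 mM |
| remark | run made earlier | run made earlier |  |
| time |  |  | 4.0 d |

| run | time / d | J / % | E / % |
|---|---|---|---|
| eta | 0.333 | 45.3 | 21.3 |
| eta | 0.833 | 33.3 | 17.2 |
| eta | 1.67 | 23.6 | 12.5 |
| eta | 2.50 | 18.0 | 9.5 |
| eta | 4.00 | 12.8 | 10.8 |
| eta | 5.00 | 9.4 | 8.5 |
| theta | 0.333 | 42.5 | 23.5 |
| theta | 0.833 | 28.6 | 18.4 |
| theta | 1.67 | 21.8 | 13.8 |
| theta | 2.50 | 17.5 | 14.4 |
| theta | 4.00 | 13.8 | 11.3 |
| theta | 5.00 | 11.4 | 11.8 |

(scatter of a reading: 1 percentage point)

1. why nothing more happens at 4.0 d, or that something still does (Q has run out first / forward and back rates have come level / it is still moving / all of J has reacted)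
2. part of the J gone at 4.0 d
3. the E standing at 4.0 d, as a percentage of the J charged
4. the G standing at 4.0 d, as a percentage of the J charged
5. amount of E if the flask were left three thousand times as long, in percent of the J charged

- the reaction counts as stopped when no species that holds the J changes by six tenths of a point or more over the second half of the time

**No constants.** We hold no rate constant for this flask, so we reckon from the charges, taken as fractions of the J charged. Each exchange costs one Q: J takes one to become E, and E takes a second to become G.

**Bench rule.** The usual balance says that J gone and not standing as E is G. At the last eta reading this gives G of 82.1%. That G with its E would have cost 3.45 times the Q charged in the eta run, so the rule breaks down once E plus twice G passes the Q charge.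

**Q ceiling.** Our bound from the charge, a stoichiometric limit, is the Q ceiling, half of the Q charge left after paying for E. For this flask we take E from the theta reading at 4.00 d, 11.3%, which gives a ceiling of 44.4%. The same theta reading leaves 74.9% of the J charged neither J nor E, more than the ceiling. So we commit to G below the ceiling in this flask, and, if its J and E stand near those of the theta run, to about 30.5% of the J charged or more in some unlisted form that took no Q.

**The forecast.** The forecast says it is still moving, with 87% of J gone, E at 11.5%, G at 75.5%, and E at 2% if the flask is left very much longer. On G it says “G is about 75.5% by balance”, which stands above our ceiling, and there we part.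

**The result.** In the flask it is still moving, with 86.7% of J gone, E at 13.1%, G at 20.4%, and E at 0.549% if it is left very much longer.

    E + Q ⇌ D + G (K = 1.80, k = 0.130 /M/min)
    J + Q ⇌ D + E (K = 1.10, k = 0.170 /M/min)
    2 J → J2 (k = 0.0340 /M/min)

**Less Q.** The G of this flask is 46.0% of our ceiling of 44.4%. We carry the ceiling and that share to a neighbouring flask charged with 5.0 mM of Q, the other charge and the time held. Its Q charge is 25.0% of the J charged and its E is 7.02%, so its ceiling is 8.99%, and the share gives 4.14%. At 4.00 d that neighbour holds 5.12% of G, with 31% of its own Q left and J2, two J joined without Q, at 75.4% of the J charged.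

The runs were computed from invented constants.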